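## Retrosynthetic overview

- Target 20 comes from aryl ketone 17 by Corey–Bakshi–Shibata reduction, desilylation and hydrogenolysis; 17 comes from Weinreb amide 13 and the aryllithium of bromide 14 (C4a–aryl bond).
- 13 comes from trans monoester 12, and 12 from the 4,4-diester 10 by Krapcho dealkoxycarbonylation with equilibration of C4.
- Feature: in the ring O1–C2–C3–C4–C5, C2 is benzylic to the para-oxygenated guaiacyl ring (donor) and C4 can carry two esters (acceptor). C2–C3–C4 is therefore a hidden donor–acceptor cyclopropane and O1–C5 is one formaldehyde; 10 comes from cyclopropane 7 and formaldehyde 8, forming O1–C2 and C4–C5.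
- 7 comes from formylcyclopropane 5 (reduction, silylation); 5 from enal 3 and bromomalonate 4 (amine-catalysed Michael/alkylation, sets C3); 3 from aldehyde 1 and ylide 2.
- Ring order: cyclopropane (step 2), then the tetrahydrofuran (step 5), the only ring of the target that is built; both arenes are bought.

Key step: step 5

Assumption: tetrahydrofuran positions are numbered as in the target in every name (O1, C2 guaiacyl carbon, C3 with exocyclic C3a, C4 with exocyclic C4a, C5), and the primary alcohol is carried as a TIPS ether, which goes on at −78 °C without an alkoxide and leaves only aryl benzyl ethers for the final hydrogenolysis.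

## Route

Step 1
Reactants: 1 4-(benzyloxy)-3-methoxybenzaldehyde; 2 (triphenylphosphoranylidene)acetaldehyde
Product: 3 (E)-3-[4-(benzyloxy)-3-methoxyphenyl]prop-2-enal
Conditions: 2 (1.05 equiv), toluene, 80 °C
Reagents that add atoms: none
Why: Wittig olefination with the formyl-stabilised ylide gives the E-enal, and keeping the ylide near one equivalent limits a second homologation to the dienal.

Step 2
Reactants: 3 (E)-3-[4-(benzyloxy)-3-methoxyphenyl]prop-2-enal; 4 dimethyl bromomalonate
Product: 5 dimethyl (2S,3R)-2-[4-(benzyloxy)-3-methoxyphenyl]-3-formylcyclopropane-1,1-dicarboxylate (aryl and formyl trans)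
Conditions: (S)-α,α-diphenylprolinol trimethylsilyl ether (20 mol %), 2,6-lutidine (1.1 equiv), CH2Cl2, 0 °C → rt
Reagents that add atoms: none
Why: Amine-catalysed Michael-initiated ring closure (iminium, then enamine): the bromomalonate adds to the β-carbon of the E-iminium ion on the face away from the diphenyl(silyloxy)methyl group and the enamine then displaces bromide in a 3-exo-tet closure on the same face, which sets both cyclopropane stereocentres trans and, with the (S)-catalyst, as (2S,3R).

Step 3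
Reactants: 5 dimethyl (2S,3R)-2-[4-(benzyloxy)-3-methoxyphenyl]-3-formylcyclopropane-1,1-dicarboxylate
Product: 6 dimethyl (2S,3R)-2-[4-(benzyloxy)-3-methoxyphenyl]-3-(hydroxymethyl)cyclopropane-1,1-dicarboxylate
Conditions: NaBH4, CeCl3·7H2O, MeOH–CH2Cl2, −78 °C; sat. aq NH4Cl at −78 °C; crude product used at once
Reagents that add atoms: none
Why: Luche-type borohydride reduction takes only the aldehyde, and the low temperature and cold, weakly acidic quench are chosen so that the new hydroxyl does not close onto the cis ester as a lactone; no stereocentre is touched.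

Step 4
Reactants: 6 dimethyl (2S,3R)-2-[4-(benzyloxy)-3-methoxyphenyl]-3-(hydroxymethyl)cyclopropane-1,1-dicarboxylate
Product: 7 dimethyl (2S,3R)-2-[4-(benzyloxy)-3-methoxyphenyl]-3-{[(triisopropylsilyl)oxy]methyl}cyclopropane-1,1-dicarboxylate
Conditions: TIPSOTf (1.2 equiv), 2,6-lutidine (2 equiv), CH2Cl2, −78 °C
Reagents that add atoms: triisopropylsilyl trifluoromethanesulfonate, CC(C)[Si](C(C)C)(C(C)C)OS(=O)(=O)C(F)(F)F
Why: O-Silylation with a silyl triflate and a hindered pyridine base needs no alkoxide and is fast at −78 °C, so the hydroxy diester is capped before it can lactonise, and the TIPS ether should tolerate the Lewis acid, the hot chloride and the organolithium that follow.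

Step 5
Reactants: 7 dimethyl (2S,3R)-2-[4-(benzyloxy)-3-methoxyphenyl]-3-{[(triisopropylsilyl)oxy]methyl}cyclopropane-1,1-dicarboxylate; 8 formaldehyde (charged as paraformaldehyde)
Product: 10 dimethyl (2S,3R)-2-[4-(benzyloxy)-3-methoxyphenyl]-3-{[(triisopropylsilyl)oxy]methyl}tetrahydrofuran-4,4-dicarboxylate (2,3-trans), via 2,3-cis tetrahydrofuran diester 9 (not isolated)
Conditions: (CH2O)n (5 equiv), Sc(OTf)3 (10 mol %), 4 Å MS, ClCH2CH2Cl (0.05 M), rt, then 45 °C until 9 has equilibrated to 10
Reagents that add atoms: none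
Why: Sc(III) chelates the geminal diester and, helped by the 4-benzyloxy-3-methoxyphenyl donor, the cyclopropane bond between the aryl-bearing carbon (future C2) and the malonate carbon (future C4) heterolyses to a benzylic cation/malonate ion pair; the formaldehyde oxygen bonds to C2 and the resulting oxocarbenium carbon C5 is trapped by the scandium malonate at C4, so O1–C2 and C4–C5 form in one operation. The closest known reaction type is the Lewis-acid (3+2) annulation of 2-arylcyclopropane-1,1-diesters with aldehydes to tetrahydrofuran diesters. The one new ring closes by an aldol-type 5-(enolexo)-endo-trig attack of the malonate on the oxocarbenium ion. C3 lies outside the breaking bond and keeps the configuration set in step 2, so C2 is the only new stereocentre: invertive attack on the trans cyclopropane should first give the 2,3-cis diester 9, and because the electron-rich aryl group lets the benzylic C2–O1 bond re-ionise under the same Lewis acid (the annulation is also reversible by retro-aldol), warming is expected to drain the mixture to the 2,3-trans diester 10, in which the aryl and silyloxymethyl groups avoid each other. The step needs cleavage of the C2–C4 bond and not the C3–C4 bond, which the aryl donor on C2 (against a plain alkyl group on C3) secures. It also needs formaldehyde to be captured faster than the ring-opened dipole loses a proton or oligomerises, for which excess paraformaldehyde and dilution are used.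

Step 6
Reactants: 10 dimethyl (2S,3R)-2-[4-(benzyloxy)-3-methoxyphenyl]-3-{[(triisopropylsilyl)oxy]methyl}tetrahydrofuran-4,4-dicarboxylate
Product: 12 methyl (2S,3R,4S)-2-[4-(benzyloxy)-3-methoxyphenyl]-3-{[(triisopropylsilyl)oxy]methyl}tetrahydrofuran-4-carboxylate (2,3-trans, 3,4-trans), via 3,4-cis monoester 11 (not isolated)
Conditions: NaCl (3 equiv), H2O (2 equiv), DMSO, 150 °C; then NaOMe (0.2 equiv), MeOH, rt
Reagents that add atoms: none
Why: Krapcho dealkoxycarbonylation (chloride attacks one ester methyl, the carboxylate loses CO2, the ester enolate is protonated) removes the surplus ester, and methoxide then equilibrates the 3,4-cis epimer 11 through the enolate to the 3,4-trans ester, which sets C4 by thermodynamic control.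

Step 7
Reactants: 12 methyl (2S,3R,4S)-2-[4-(benzyloxy)-3-methoxyphenyl]-3-{[(triisopropylsilyl)oxy]methyl}tetrahydrofuran-4-carboxylate
Product: 13 (2S,3R,4S)-2-[4-(benzyloxy)-3-methoxyphenyl]-N-methoxy-N-methyl-3-{[(triisopropylsilyl)oxy]methyl}tetrahydrofuran-4-carboxamide
Conditions: MeNH(OMe)·HCl (3 equiv), i-PrMgCl (6 equiv), THF, −20 → 0 °C
Reagents that add atoms: N,O-dimethylhydroxylamine hydrochloride, CNOC.Cl
Why: Weinreb amide formation by aminolysis of the methyl ester with the chloromagnesium amide is reliable for hindered esters, and since C4 is already the more stable epimer any reversible enolisation does not change it.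

Step 8
Reactants: 13 (2S,3R,4S)-2-[4-(benzyloxy)-3-methoxyphenyl]-N-methoxy-N-methyl-3-{[(triisopropylsilyl)oxy]methyl}tetrahydrofuran-4-carboxamide; 14 4-bromo-1,2-bis(benzyloxy)benzene
Product: 17 [3,4-bis(benzyloxy)phenyl]{(2S,3R,4S)-2-[4-(benzyloxy)-3-methoxyphenyl]-3-{[(triisopropylsilyl)oxy]methyl}tetrahydrofuran-4-yl}methanone, via 3,4-bis(benzyloxy)phenyllithium 15 (not isolated), via lithium hemiaminal adduct 16 (not isolated)
Conditions: 14 (1.6 equiv), n-BuLi (1.5 equiv), THF, −78 °C; then 13, −78 → −20 °C; sat. aq NH4Cl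
Reagents that add atoms: none
Why: Bromine–lithium exchange gives the aryllithium and the Weinreb ketone synthesis stops at the chelated tetrahedral adduct 16, so only one aryl group adds and the ketone appears on work-up with C4 unchanged.

Step 9
Reactants: 17 [3,4-bis(benzyloxy)phenyl]{(2S,3R,4S)-2-[4-(benzyloxy)-3-methoxyphenyl]-3-{[(triisopropylsilyl)oxy]methyl}tetrahydrofuran-4-yl}methanone
Product: 18 (R)-[3,4-bis(benzyloxy)phenyl]{(2S,3R,4S)-2-[4-(benzyloxy)-3-methoxyphenyl]-3-{[(triisopropylsilyl)oxy]methyl}tetrahydrofuran-4-yl}methanol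
Conditions: (S)-2-methyl-CBS-oxazaborolidine (0.5 equiv), BH3·SMe2 (1.0 equiv), THF, −20 °C; MeOH quench
Reagents that add atoms: none
Why: Corey–Bakshi–Shibata reduction: the (S)-oxazaborolidine–borane complex binds the ketone with the aryl group as the large substituent and delivers hydride to give the (R)-carbinol, the sense that Felkin–Anh attack anti to C3 also favours, so catalyst and substrate bias should be matched.

Step 10
Reactants: 18 (R)-[3,4-bis(benzyloxy)phenyl]{(2S,3R,4S)-2-[4-(benzyloxy)-3-methoxyphenyl]-3-{[(triisopropylsilyl)oxy]methyl}tetrahydrofuran-4-yl}methanol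
Product: 19 (R)-[3,4-bis(benzyloxy)phenyl]{(2S,3R,4S)-2-[4-(benzyloxy)-3-methoxyphenyl]-3-(hydroxymethyl)tetrahydrofuran-4-yl}methanol
Conditions: TBAF (1.2 equiv), THF, 0 °C → rt
Reagents that add atoms: none
Why: Fluoride-mediated desilylation cleaves only the Si–O bond and leaves the aryl benzyl ethers and both benzylic C–O bonds alone.

Step 11
Reactants: 19 (R)-[3,4-bis(benzyloxy)phenyl]{(2S,3R,4S)-2-[4-(benzyloxy)-3-methoxyphenyl]-3-(hydroxymethyl)tetrahydrofuran-4-yl}methanol
Product: 20 4-{(R)-hydroxy[(2S,3R,4S)-2-(4-hydroxy-3-methoxyphenyl)-3-(hydroxymethyl)tetrahydrofuran-4-yl]methyl}benzene-1,2-diol (CNP0197133.1)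
Conditions: H2 (1 atm), 10 % Pd/C, EtOAc–MeOH, rt, stopped as soon as the benzyl ethers are gone
Reagents that add atoms: none
Why: Catalytic hydrogenolysis cleaves the three aryl benzyl ethers quickly under neutral conditions, much faster than the benzylic C4a–OH and C2–O1 bonds, so stopping at full debenzylation should give the target with all four stereocentres intact.

## Compound list

1 | 4-(benzyloxy)-3-methoxybenzaldehyde | COc1cc(C=O)ccc1OCc1ccccc1 | starting material
2 | (triphenylphosphoranylidene)acetaldehyde | O=CC=P(c1ccccc1)(c1ccccc1)c1ccccc1 | starting material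
3 | (E)-3-[4-(benzyloxy)-3-methoxyphenyl]prop-2-enal | COc1cc(/C=C/C=O)ccc1OCc1ccccc1 | intermediate
4 | dimethyl bromomalonate | COC(=O)C(Br)C(=O)OC | starting material
5 | dimethyl (2S,3R)-2-[4-(benzyloxy)-3-methoxyphenyl]-3-formylcyclopropane-1,1-dicarboxylate | COc1cc([C@H]2C(C(=O)OC)(C(=O)OC)[C@@H]2C=O)ccc1OCc1ccccc1 | intermediate
6 | dimethyl (2S,3R)-2-[4-(benzyloxy)-3-methoxyphenyl]-3-(hydroxymethyl)cyclopropane-1,1-dicarboxylate | COc1cc([C@H]2C(C(=O)OC)(C(=O)OC)[C@@H]2CO)ccc1OCc1ccccc1 | intermediate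
7 | dimethyl (2S,3R)-2-[4-(benzyloxy)-3-methoxyphenyl]-3-{[(triisopropylsilyl)oxy]methyl}cyclopropane-1,1-dicarboxylate (aryl and CH2OTIPS trans) | COc1cc([C@H]2C(C(=O)OC)(C(=O)OC)[C@@H]2CO[Si](C(C)C)(C(C)C)C(C)C)ccc1OCc1ccccc1 | intermediate
8 | formaldehyde (charged as paraformaldehyde) | C=O | starting material
9 | dimethyl (2R,3R)-2-[4-(benzyloxy)-3-methoxyphenyl]-3-{[(triisopropylsilyl)oxy]methyl}tetrahydrofuran-4,4-dicarboxylate (2,3-cis) | COc1cc([C@@H]2OCC(C(=O)OC)(C(=O)OC)[C@@H]2CO[Si](C(C)C)(C(C)C)C(C)C)ccc1OCc1ccccc1 | intermediate (not isolated)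
10 | dimethyl (2S,3R)-2-[4-(benzyloxy)-3-methoxyphenyl]-3-{[(triisopropylsilyl)oxy]methyl}tetrahydrofuran-4,4-dicarboxylate (2,3-trans) | COc1cc([C@H]2OCC(C(=O)OC)(C(=O)OC)[C@@H]2CO[Si](C(C)C)(C(C)C)C(C)C)ccc1OCc1ccccc1 | intermediate
11 | methyl (2S,3R,4R)-2-[4-(benzyloxy)-3-methoxyphenyl]-3-{[(triisopropylsilyl)oxy]methyl}tetrahydrofuran-4-carboxylate (3,4-cis) | COc1cc([C@H]2OC[C@H](C(=O)OC)[C@@H]2CO[Si](C(C)C)(C(C)C)C(C)C)ccc1OCc1ccccc1 | intermediate (not isolated)
12 | methyl (2S,3R,4S)-2-[4-(benzyloxy)-3-methoxyphenyl]-3-{[(triisopropylsilyl)oxy]methyl}tetrahydrofuran-4-carboxylate | COc1cc([C@H]2OC[C@@H](C(=O)OC)[C@@H]2CO[Si](C(C)C)(C(C)C)C(C)C)ccc1OCc1ccccc1 | intermediate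
13 | (2S,3R,4S)-2-[4-(benzyloxy)-3-methoxyphenyl]-N-methoxy-N-methyl-3-{[(triisopropylsilyl)oxy]methyl}tetrahydrofuran-4-carboxamide | COc1cc([C@H]2OC[C@@H](C(=O)N(C)OC)[C@@H]2CO[Si](C(C)C)(C(C)C)C(C)C)ccc1OCc1ccccc1 | intermediate
14 | 4-bromo-1,2-bis(benzyloxy)benzene | Brc1ccc(OCc2ccccc2)c(OCc2ccccc2)c1 | starting material
15 | 3,4-bis(benzyloxy)phenyllithium | [Li]c1ccc(OCc2ccccc2)c(OCc2ccccc2)c1 | intermediate (not isolated)
16 | lithium hemiaminal adduct of 13 and 15 (lithium alkoxide of the N-methoxy-N-methyl carbinolamine, either configuration at the new carbon) | COc1cc([C@H]2OC[C@@H](C([O-])(N(C)OC)c3ccc(OCc4ccccc4)c(OCc4ccccc4)c3)[C@@H]2CO[Si](C(C)C)(C(C)C)C(C)C)ccc1OCc1ccccc1.[Li+] | intermediate (not isolated)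
17 | [3,4-bis(benzyloxy)phenyl]{(2S,3R,4S)-2-[4-(benzyloxy)-3-methoxyphenyl]-3-{[(triisopropylsilyl)oxy]methyl}tetrahydrofuran-4-yl}methanone | COc1cc([C@H]2OC[C@@H](C(=O)c3ccc(OCc4ccccc4)c(OCc4ccccc4)c3)[C@@H]2CO[Si](C(C)C)(C(C)C)C(C)C)ccc1OCc1ccccc1 | intermediate
18 | (R)-[3,4-bis(benzyloxy)phenyl]{(2S,3R,4S)-2-[4-(benzyloxy)-3-methoxyphenyl]-3-{[(triisopropylsilyl)oxy]methyl}tetrahydrofuran-4-yl}methanol | COc1cc([C@H]2OC[C@@H]([C@@H](O)c3ccc(OCc4ccccc4)c(OCc4ccccc4)c3)[C@@H]2CO[Si](C(C)C)(C(C)C)C(C)C)ccc1OCc1ccccc1 | intermediate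
19 | (R)-[3,4-bis(benzyloxy)phenyl]{(2S,3R,4S)-2-[4-(benzyloxy)-3-methoxyphenyl]-3-(hydroxymethyl)tetrahydrofuran-4-yl}methanol | COc1cc([C@H]2OC[C@@H]([C@@H](O)c3ccc(OCc4ccccc4)c(OCc4ccccc4)c3)[C@@H]2CO)ccc1OCc1ccccc1 | intermediate
20 | 4-{(R)-hydroxy[(2S,3R,4S)-2-(4-hydroxy-3-methoxyphenyl)-3-(hydroxymethyl)tetrahydrofuran-4-yl]methyl}benzene-1,2-diol | COc1cc([C@H]2OC[C@@H]([C@@H](O)c3ccc(O)c(O)c3)[C@@H]2CO)ccc1O | target

## Step count and risks

Total step count: 11. Longest linear sequence: 11 steps (1 to 20); bromide 14 enters in step 8 without steps of its own.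

Steps most likely to fail:

1. **Step 5 (key annulation).** C2 may stay at the kinetic 2,3-cis stage if re-ionisation of the benzylic C–O bond is slow. The ring-opened dipole may also be lost by proton loss from C3 to a styrene, by oligomerisation, or by Friedel–Crafts hydroxymethylation of the electron-rich ring before formaldehyde is captured. The fallback makes the same two bonds stepwise, sets out from 7 and returns at 10. Lewis-acid methanolysis of 7 (Yb(OTf)3, MeOH–CH2Cl2, rt) opens the aryl–malonate bond to the benzylic methyl ether dimethyl 2-{(2R)-1-[4-(benzyloxy)-3-methoxyphenyl]-1-methoxy-3-[(triisopropylsilyl)oxy]propan-2-yl}malonate F1, of which either benzylic epimer serves. Base-catalysed hydroxymethylation of the malonate C–H (aqueous formaldehyde, catalytic K2CO3, THF) gives dimethyl 2-(hydroxymethyl)-2-{(2R)-1-[4-(benzyloxy)-3-methoxyphenyl]-1-methoxy-3-[(triisopropylsilyl)oxy]propan-2-yl}malonate F2. Catalytic camphorsulfonic acid in CH2Cl2 then ionises the benzylic ether, and the primary hydroxyl closes O1–C2 reversibly, which should deliver the 2,3-trans diester 10.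

2. **Step 3 (aldehyde reduction).** The new hydroxymethyl group may close onto the cis ester (lactonisation) during reduction or before silylation. The fallback puts the silyl ether in place before the cyclopropane exists, sets out from 3 and returns at 7. 1,2-Reduction of enal 3 (NaBH4, CeCl3·7H2O, MeOH, 0 °C) gives (E)-3-[4-(benzyloxy)-3-methoxyphenyl]prop-2-en-1-ol F3. Silylation (TIPSCl, imidazole, DMF) gives (E)-{3-[4-(benzyloxy)-3-methoxyphenyl]allyloxy}triisopropylsilane F4. Copper(I)/chiral bis(oxazoline)-catalysed carbene transfer from dimethyl 2-(phenyl-λ3-iodanylidene)malonate (toluene, 0 °C → rt) then cyclopropanates the E-alkene stereospecifically to the trans diester 7. The ligand enantiomer is to be chosen, and the sense checked, against 7 from the main route.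

3. **Step 9 (ketone reduction).** Facial selectivity of hydride delivery may be too low if the oxazaborolidine distinguishes the aryl group poorly from the branched ring carbon. The fallback corrects the carbinol by inversion, sets out from 17 and returns at 18. Reduction of 17 with NaBH4 (MeOH, −20 °C) under Felkin–Anh control alone should give 18 together with its epimer, and the two are separated. The epimer (S)-[3,4-bis(benzyloxy)phenyl]{(2S,3R,4S)-2-[4-(benzyloxy)-3-methoxyphenyl]-3-{[(triisopropylsilyl)oxy]methyl}tetrahydrofuran-4-yl}methanol F5 is inverted by Mitsunobu reaction (4-nitrobenzoic acid, PPh3, DIAD, THF, 0 °C) to the (R)-4-nitrobenzoate of 18 F6. Methanolysis of F6 (K2CO3, MeOH) gives 18.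

## Further compounds

F1 | step 5 | dimethyl 2-{(2R)-1-[4-(benzyloxy)-3-methoxyphenyl]-1-methoxy-3-[(triisopropylsilyl)oxy]propan-2-yl}malonate | COc1cc(C(OC)[C@@H](CO[Si](C(C)C)(C(C)C)C(C)C)C(C(=O)OC)C(=O)OC)ccc1OCc1ccccc1
F2 | step 5 | dimethyl 2-(hydroxymethyl)-2-{(2R)-1-[4-(benzyloxy)-3-methoxyphenyl]-1-methoxy-3-[(triisopropylsilyl)oxy]propan-2-yl}malonate | COc1cc(C(OC)[C@@H](CO[Si](C(C)C)(C(C)C)C(C)C)C(CO)(C(=O)OC)C(=O)OC)ccc1OCc1ccccc1
F3 | step 3 | (E)-3-[4-(benzyloxy)-3-methoxyphenyl]prop-2-en-1-ol | COc1cc(/C=C/CO)ccc1OCc1ccccc1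
F4 | step 3 | (E)-{3-[4-(benzyloxy)-3-methoxyphenyl]allyloxy}triisopropylsilane | COc1cc(/C=C/CO[Si](C(C)C)(C(C)C)C(C)C)ccc1OCc1ccccc1
F5 | step 9 | (S)-[3,4-bis(benzyloxy)phenyl]{(2S,3R,4S)-2-[4-(benzyloxy)-3-methoxyphenyl]-3-{[(triisopropylsilyl)oxy]methyl}tetrahydrofuran-4-yl}methanol | COc1cc([C@H]2OC[C@@H]([C@H](O)c3ccc(OCc4ccccc4)c(OCc4ccccc4)c3)[C@@H]2CO[Si](C(C)C)(C(C)C)C(C)C)ccc1OCc1ccccc1
F6 | step 9 | (R)-[3,4-bis(benzyloxy)phenyl]{(2S,3R,4S)-2-[4-(benzyloxy)-3-methoxyphenyl]-3-{[(triisopropylsilyl)oxy]methyl}tetrahydrofuran-4-yl}methyl 4-nitrobenzoate | COc1cc([C@H]2OC[C@@H]([C@@H](OC(=O)c3ccc(cc3)[N+](=O)[O-])c3ccc(OCc4ccccc4)c(OCc4ccccc4)c3)[C@@H]2CO[Si](C(C)C)(C(C)C)C(C)C)ccc1OCc1ccccc1
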